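**Plan**

- Retrosynthesis (lignan numbering: C7 = free carbinol carbon; C8 and C8' = oxolane carbons bearing C7 and the C9'H2OH arm; C7' = aryl-bearing ring carbon; C9 = ring CH2; O1 = ring oxygen): cut aryl–C7 first, then C7–O, the ring bond C8–C8', the ether bond O1–C9 and the chain bond C7'–C8'.
- Enabling feature: C7 is an exocyclic secondary benzylic carbinol carbon bonded only to H, the guaiacyl ring and ring carbon C8. This is the retron of a boronate 1,2-metallate shift followed by oxidation. As C7H2–OCb it is the only carbamate-activated position, it has no β-leaving group (O1 is γ), and C8 is never α to a carbonyl, so it cannot epimerise.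
- Forward: silylated vanillin → C7'–C8'–C9' allylic alcohol → O1–C9 propargyl ether → oxirane → oxolane ring by 5-exo-dig radical C8'–C8 closure → C7 hydroxylation and carbamoylation → union with the aryl boronate at C7 → desilylation.
- Stereochemistry: C7' from a Sharpless kinetic resolution; C8' relayed from C7' in the trans-selective ring closure; C8 from hydroboration anti to the C8' arm; C7 from (−)-sparteine (reagent control), carried stereospecifically through borylation, aryl migration and oxidation.

Key step: step 11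

Abbreviations: Ar = 3-methoxy-4-[(triisopropylsilyl)oxy]phenyl; TIPS = triisopropylsilyl; Cb = N,N-diisopropylcarbamoyl; pin = pinacolato.

Remark: the target is assumed to be acid-labile (benzylic ionisation at C7 would close the second oxolane ring to pinoresinol), so late work-ups are kept neutral or buffered.

**Step 1**
Reactants: 1 vanillin
Product: 2 3-methoxy-4-[(triisopropylsilyl)oxy]benzaldehyde
Conditions: TIPSCl, imidazole, DMF, rt
Reagents that add atoms: triisopropylsilyl chloride, CC(C)[Si](Cl)(C(C)C)C(C)C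
Why: Imidazole-promoted silylation of the phenol gives a base-stable, fluoride-labile ether that should survive Grignard, NaH, trivalent titanium and s-BuLi conditions.

**Step 2**
Reactants: 2 3-methoxy-4-[(triisopropylsilyl)oxy]benzaldehyde; 3 vinylmagnesium bromide
Product: 4 rac-1-Ar-prop-2-en-1-ol
Conditions: THF, −78 → 0 °C; aq. NH4Cl
Reagents that add atoms: none
Why: Grignard 1,2-addition to the aromatic aldehyde should give the racemic aryl vinyl carbinol that carries C7', C8' and C9'.

**Step 3**
Reactants: 4 rac-1-Ar-prop-2-en-1-ol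
Product: 5 (S)-1-Ar-prop-2-en-1-ol
Conditions: Ti(OiPr)4 (1.0 equiv), L-(+)-diisopropyl tartrate (1.2 equiv), t-BuOOH (0.6 equiv), 4 Å MS, CH2Cl2, −20 °C
Reagents that add atoms: none
Why: Sharpless kinetic resolution by asymmetric epoxidation: with the L-(+)-tartrate the (R)-enantiomer should be epoxidised much faster, so the unreacted (S)-alcohol, which has the C7' configuration of the target, is recovered enantioenriched (at most half of 4 is usable).

**Step 4**
Reactants: 5 (S)-1-Ar-prop-2-en-1-ol; 6 propargyl bromide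
Product: 7 (S)-3-Ar-3-(prop-2-yn-1-yloxy)prop-1-ene
Conditions: NaH, Bu4NI (cat.), THF, 0 °C → rt
Reagents that add atoms: none
Why: Williamson etherification of the sodium alkoxide forms the O1–C9 bond without touching the C7' stereocentre.

**Step 5**
Reactants: 7 (S)-3-Ar-3-(prop-2-yn-1-yloxy)prop-1-ene
Product: 8 2-[(R)-Ar(prop-2-yn-1-yloxy)methyl]oxirane (both oxirane epimers)
Conditions: mCPBA, NaHCO3, CH2Cl2, 0 °C → rt
Reagents that add atoms: meta-chloroperoxybenzoic acid, OOC(=O)c1cccc(Cl)c1
Why: Prilezhaev epoxidation of the terminal alkene (alkyne and arene react far more slowly); the configuration of the new oxirane carbon does not matter because it becomes a planar radical in step 6.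

**Step 6**
Reactants: 8 2-[(R)-Ar(prop-2-yn-1-yloxy)methyl]oxirane
Product: 9 [(2S,3R)-2-Ar-4-methylideneoxolan-3-yl]methanol
Conditions: Cp2TiCl2 (2.5 equiv), Zn dust, THF, rt (preformed Cp2TiCl added slowly); then 1 M HCl, 0 °C, brief
Reagents that add atoms: none
Why: Nugent–RajanBabu reductive epoxide opening by the trivalent titanium reagent Cp2TiCl should give the secondary C8' radical with a titanium alkoxide on C9', which closes 5-exo-dig onto the alkyne (C8'–C8 bond) and is quenched by hydrogen abstraction from THF; aryl and CH2O groups should end up trans (both pseudo-equatorial in the chair-like transition state), so C8' (R) is relayed from C7'.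

**Step 7**
Reactants: 9 [(2S,3R)-2-Ar-4-methylideneoxolan-3-yl]methanol
Product: 10 (2S,3R)-2-Ar-4-methylidene-3-[(triisopropylsilyloxy)methyl]oxolane
Conditions: TIPSCl, imidazole, DMAP (cat.), DMF, rt
Reagents that add atoms: triisopropylsilyl chloride, CC(C)[Si](Cl)(C(C)C)C(C)C
Why: Silylation of the primary C9' alcohol differentiates it from the C7 oxygen to come and makes the C8' arm bulky and non-coordinating for steps 8 and 11.

**Step 8**
Reactants: 10 (2S,3R)-2-Ar-4-methylidene-3-[(triisopropylsilyloxy)methyl]oxolane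
Product: 12 [(3S,4R,5S)-5-Ar-4-[(triisopropylsilyloxy)methyl]oxolan-3-yl]methanol, via B-alkyl-9-BBN adduct 11 (not isolated)
Conditions: 9-BBN, THF, 0 °C → rt; then 30% H2O2, 3 M aq. NaOAc, 0 °C → rt
Reagents that add atoms: hydrogen peroxide, OO
Why: Anti-Markovnikov syn-hydroboration with bulky 9-BBN should occur on the alkene face anti to the adjacent CH2OTIPS arm, delivering H to C8 on that face and placing the new CH2OH cis to C9' (sets C8); buffered oxidation with retention keeps the aryl silyl ethers.

**Step 9**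
Reactants: 12 [(3S,4R,5S)-5-Ar-4-[(triisopropylsilyloxy)methyl]oxolan-3-yl]methanol
Product: 13 [(3R,4R,5S)-5-Ar-4-[(triisopropylsilyloxy)methyl]oxolan-3-yl]methyl N,N-diisopropylcarbamate
Conditions: CbCl, Et3N, DMAP (cat.), CH2Cl2, reflux
Reagents that add atoms: N,N-diisopropylcarbamoyl chloride, CC(C)N(C(C)C)C(Cl)=O
Why: Acylation of the primary alcohol with the hindered carbamoyl chloride installs the group that both directs α-lithiation and later leaves in the 1,2-shift.

**Step 10**
Reactants: 14 2-methoxy-4-(4,4,5,5-tetramethyl-1,3,2-dioxaborolan-2-yl)phenol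
Product: 15 2-Ar-4,4,5,5-tetramethyl-1,3,2-dioxaborolane
Conditions: TIPSCl, imidazole, CH2Cl2, rt
Reagents that add atoms: triisopropylsilyl chloride, CC(C)[Si](Cl)(C(C)C)C(C)C
Why: Silylation of the commercially available phenol boronate removes the acidic proton that would quench the organolithium in step 11.

**Step 11**
Reactants: 13 [(3R,4R,5S)-5-Ar-4-[(triisopropylsilyloxy)methyl]oxolan-3-yl]methyl N,N-diisopropylcarbamate; 15 2-Ar-4,4,5,5-tetramethyl-1,3,2-dioxaborolane
Product: 19 (R)-Ar[(3R,4R,5S)-5-Ar-4-[(triisopropylsilyloxy)methyl]oxolan-3-yl]methanol, via lithiated carbamate 16 (not isolated), via boronate complex 17 (not isolated), via boronic ester 18 (not isolated)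
Conditions: s-BuLi (1.3 equiv), (−)-sparteine (1.3 equiv), Et2O, −78 °C, 5 h; 15 (1.5 equiv), −78 °C, 1 h, then rt (MgBr2·OEt2 and reflux if migration is slow); then 30% H2O2, 2 M NaOH, THF, 0 °C
Reagents that add atoms: hydrogen peroxide, OO
Why: Hoppe–Aggarwal lithiation–borylation: s-BuLi/(−)-sparteine, pre-complexed to the carbamate C=O, should remove the pro-S hydrogen of the C7 methylene to give the configurationally stable (S)-α-lithio carbamate 16, which is borylated by 15 with retention to the boronate 17; on warming the electron-rich aryl group undergoes a stereospecific 1,2-metallate shift from boron to C7 anti to the departing carbamate (inversion), forming the aryl–C7 bond in 18, and peroxide oxidation replaces boron by OH with retention. The closest known reaction type is the reagent-controlled homologation of aryl pinacol boronates with sparteine-lithiated primary alkyl carbamates to secondary benzylic alcohols. No ring is closed. The C7 stereocentre (R) is controlled by (−)-sparteine (S-lithio, then retention, inversion, retention), while the existing C8 centre is a spectator that cannot epimerise because C7 is never a carbonyl carbon. The step needs site selectivity for the C7–H bonds over the benzylic C7'–H and the aryl ortho hydrogens, which the complex-induced proximity effect of the carbamate at −78 °C in Et2O should secure; it also needs migration rather than reversal of the boronate, which the high migratory aptitude of the para-oxygenated aryl group and the absence of a β-leaving group (O1 is γ to C7) should secure.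

**Step 12**
Reactants: 19 (R)-Ar[(3R,4R,5S)-5-Ar-4-[(triisopropylsilyloxy)methyl]oxolan-3-yl]methanol
Product: 20 target
Conditions: TBAF (3.5 equiv), AcOH (3.5 equiv), THF, 0 °C → rt; pH 7 work-up
Reagents that add atoms: none
Why: Fluoride cleavage of the two aryl and one alkyl TIPS ethers under acetic acid buffering should avoid both base-induced quinone methide formation and acid-catalysed ionisation at C7; no stereocentre is touched.

**Compound list**

1 | vanillin (4-hydroxy-3-methoxybenzaldehyde) | COc1cc(C=O)ccc1O | starting material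
2 | 3-methoxy-4-[(triisopropylsilyl)oxy]benzaldehyde | COc1cc(C=O)ccc1O[Si](C(C)C)(C(C)C)C(C)C | intermediate
3 | vinylmagnesium bromide | C=C[Mg]Br | starting material
4 | rac-1-Ar-prop-2-en-1-ol | COc1cc(C(O)C=C)ccc1O[Si](C(C)C)(C(C)C)C(C)C | intermediate
5 | (S)-1-Ar-prop-2-en-1-ol | COc1cc([C@@H](O)C=C)ccc1O[Si](C(C)C)(C(C)C)C(C)C | intermediate
6 | propargyl bromide (3-bromoprop-1-yne) | C#CCBr | starting material
7 | (S)-3-Ar-3-(prop-2-yn-1-yloxy)prop-1-ene | COc1cc([C@@H](OCC#C)C=C)ccc1O[Si](C(C)C)(C(C)C)C(C)C | intermediate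
8 | 2-[(R)-Ar(prop-2-yn-1-yloxy)methyl]oxirane, both oxirane epimers | COc1cc([C@@H](OCC#C)C2CO2)ccc1O[Si](C(C)C)(C(C)C)C(C)C | intermediate
9 | [(2S,3R)-2-Ar-4-methylideneoxolan-3-yl]methanol (2,3-trans) | COc1cc([C@H]2OCC(=C)[C@@H]2CO)ccc1O[Si](C(C)C)(C(C)C)C(C)C | intermediate
10 | (2S,3R)-2-Ar-4-methylidene-3-[(triisopropylsilyloxy)methyl]oxolane | COc1cc([C@H]2OCC(=C)[C@@H]2CO[Si](C(C)C)(C(C)C)C(C)C)ccc1O[Si](C(C)C)(C(C)C)C(C)C | intermediate
11 | 9-{[(3R,4R,5S)-5-Ar-4-[(triisopropylsilyloxy)methyl]oxolan-3-yl]methyl}-9-borabicyclo[3.3.1]nonane | COc1cc([C@H]2OC[C@H](CB3C4CCCC3CCC4)[C@@H]2CO[Si](C(C)C)(C(C)C)C(C)C)ccc1O[Si](C(C)C)(C(C)C)C(C)C | intermediate (not isolated)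
12 | [(3S,4R,5S)-5-Ar-4-[(triisopropylsilyloxy)methyl]oxolan-3-yl]methanol (3,4-cis, 4,5-trans) | COc1cc([C@H]2OC[C@H](CO)[C@@H]2CO[Si](C(C)C)(C(C)C)C(C)C)ccc1O[Si](C(C)C)(C(C)C)C(C)C | intermediate
13 | [(3R,4R,5S)-5-Ar-4-[(triisopropylsilyloxy)methyl]oxolan-3-yl]methyl N,N-diisopropylcarbamate | COc1cc([C@H]2OC[C@H](COC(=O)N(C(C)C)C(C)C)[C@@H]2CO[Si](C(C)C)(C(C)C)C(C)C)ccc1O[Si](C(C)C)(C(C)C)C(C)C | intermediate
14 | 2-methoxy-4-(4,4,5,5-tetramethyl-1,3,2-dioxaborolan-2-yl)phenol | COc1cc(B2OC(C)(C)C(C)(C)O2)ccc1O | starting material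
15 | 2-Ar-4,4,5,5-tetramethyl-1,3,2-dioxaborolane | COc1cc(B2OC(C)(C)C(C)(C)O2)ccc1O[Si](C(C)C)(C(C)C)C(C)C | intermediate
16 | (S)-α-lithio derivative of carbamate 13 (lithium on C7, sparteine-bound) | COc1cc([C@H]2OC[C@H]([C@H]([Li])OC(=O)N(C(C)C)C(C)C)[C@@H]2CO[Si](C(C)C)(C(C)C)C(C)C)ccc1O[Si](C(C)C)(C(C)C)C(C)C | intermediate (not isolated)
17 | lithium (S)-boronate complex of 16 with 15 (C7 bears OCb and B(pin)Ar) | COc1cc([C@H]2OC[C@H]([C@H]([B-]3(c4ccc(O[Si](C(C)C)(C(C)C)C(C)C)c(OC)c4)OC(C)(C)C(C)(C)O3)OC(=O)N(C(C)C)C(C)C)[C@@H]2CO[Si](C(C)C)(C(C)C)C(C)C)ccc1O[Si](C(C)C)(C(C)C)C(C)C.[Li+] | intermediate (not isolated)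
18 | (R)-secondary benzylic pinacol boronic ester (C7 bears Ar and B(pin)) | COc1cc([C@H]2OC[C@H]([C@@H](B3OC(C)(C)C(C)(C)O3)c4ccc(O[Si](C(C)C)(C(C)C)C(C)C)c(OC)c4)[C@@H]2CO[Si](C(C)C)(C(C)C)C(C)C)ccc1O[Si](C(C)C)(C(C)C)C(C)C | intermediate (not isolated)
19 | (R)-Ar[(3R,4R,5S)-5-Ar-4-[(triisopropylsilyloxy)methyl]oxolan-3-yl]methanol | COc1cc([C@H]2OC[C@H]([C@@H](O)c3ccc(O[Si](C(C)C)(C(C)C)C(C)C)c(OC)c3)[C@@H]2CO[Si](C(C)C)(C(C)C)C(C)C)ccc1O[Si](C(C)C)(C(C)C)C(C)C | intermediate
20 | 4-[(2S,3R,4R)-4-[(R)-hydroxy(4-hydroxy-3-methoxyphenyl)methyl]-3-(hydroxymethyl)oxolan-2-yl]-2-methoxyphenol | COc1cc([C@H]2OC[C@H]([C@@H](O)c3ccc(O)c(OC)c3)[C@@H]2CO)ccc1O | target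

**Step count and risks**

Total step count: 12. Longest linear sequence: 11 steps (steps 1–9, 11, 12).

Most likely to fail, first: step 11. The lithiation may be diverted to the benzylic C7'–H, or the substrate's C8 centre may oppose (−)-sparteine, giving slow or poorly selective deprotonation, or the boronate may revert instead of migrating. The fallback sets out from 12. Oxidation with Dess–Martin periodinane (CH2Cl2, NaHCO3, 0 °C) should give (3R,4R,5S)-5-Ar-4-[(triisopropylsilyloxy)methyl]oxolane-3-carbaldehyde F1, used at once. Commercial 4-bromo-2-methoxyphenol is silylated (TIPSCl, imidazole) to (4-bromo-2-methoxyphenoxy)triisopropylsilane F2, and bromine–lithium exchange (n-BuLi, THF, −78 °C) gives [3-methoxy-4-(triisopropylsilyloxy)phenyl]lithium F3. Addition of F3 to F1 at −78 °C should follow the Felkin–Anh model, with the nucleophile anti to the more substituted ring carbon C8' and the carbonyl oxygen gauche to C9, and give 19 directly; any C7 epimer would be removed by chromatography. The route is rejoined at 19.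

Second: step 6. The C8' radical may be reduced by a second Cp2TiCl and lose the β-titanoxy group before it cyclises, or the ring closure may be poorly trans-selective. The fallback sets out from 7 and skips step 5. Borylative cyclisation of the 1,6-enyne (Pd(OAc)2 5 mol %, B2pin2, MeOH, toluene, 50 °C) proceeds by hydropalladation of the alkyne, 5-exo insertion of the vinyl group and boryl transfer. It should give 2-{[(2S,3S)-2-Ar-4-methylideneoxolan-3-yl]methyl}-4,4,5,5-tetramethyl-1,3,2-dioxaborolane F4 with the aryl group pseudo-equatorial (trans). Oxidation (30% H2O2, NaOH, THF, 0 °C) returns the route at 9.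

Third: step 8. Hydroboration may show poor facial selectivity, because the aryl group on the opposite face competes with the C8' arm, giving the C8 epimer alongside 12. The fallback sets out from 12 as its mixture with the C8 epimer. Dess–Martin oxidation gives (4R,5S)-5-Ar-4-[(triisopropylsilyloxy)methyl]oxolane-3-carbaldehyde as a C3 epimer mixture F5. O-Carbamoylation of its potassium enolate (KOtBu, CbCl, THF, −78 °C) gives [(4R,5S)-5-Ar-4-[(triisopropylsilyloxy)methyl]oxolan-3-ylidene]methyl N,N-diisopropylcarbamate F6, in which C8 is trigonal, so both epimers converge. Hydrogenation over palladium on carbon (Pd/C, H2 1 atm, EtOAc) should deliver hydrogen syn on the face anti to the CH2OTIPS arm and give the cis carbamate. The route is rejoined at 13, with step 9 omitted.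

**Further compounds**

F1 | step 11 | (3R,4R,5S)-5-Ar-4-[(triisopropylsilyloxy)methyl]oxolane-3-carbaldehyde | COc1cc([C@H]2OC[C@H](C=O)[C@@H]2CO[Si](C(C)C)(C(C)C)C(C)C)ccc1O[Si](C(C)C)(C(C)C)C(C)C
F2 | step 11 | (4-bromo-2-methoxyphenoxy)triisopropylsilane | COc1cc(Br)ccc1O[Si](C(C)C)(C(C)C)C(C)C
F3 | step 11 | [3-methoxy-4-(triisopropylsilyloxy)phenyl]lithium | COc1cc([Li])ccc1O[Si](C(C)C)(C(C)C)C(C)C
F4 | step 6 | 2-{[(2S,3S)-2-Ar-4-methylideneoxolan-3-yl]methyl}-4,4,5,5-tetramethyl-1,3,2-dioxaborolane | COc1cc([C@H]2OCC(=C)[C@@H]2CB3OC(C)(C)C(C)(C)O3)ccc1O[Si](C(C)C)(C(C)C)C(C)C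
F5 | step 8 | (4R,5S)-5-Ar-4-[(triisopropylsilyloxy)methyl]oxolane-3-carbaldehyde, C3 epimer mixture | COc1cc([C@H]2OCC(C=O)[C@@H]2CO[Si](C(C)C)(C(C)C)C(C)C)ccc1O[Si](C(C)C)(C(C)C)C(C)C
F6 | step 8 | [(4R,5S)-5-Ar-4-[(triisopropylsilyloxy)methyl]oxolan-3-ylidene]methyl N,N-diisopropylcarbamate, E/Z mixture | COc1cc([C@H]2OCC(=COC(=O)N(C(C)C)C(C)C)[C@@H]2CO[Si](C(C)C)(C(C)C)C(C)C)ccc1O[Si](C(C)C)(C(C)C)C(C)C
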